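(The readings are calculated with made-up constants.)

Alder repeats the midnight amounts, and maple, ash and oak change how those amounts go in.

| flask | substrate | reagent | remark | time |
|---|---|---|---|---|
| midnight | 16 mM | 2 equiv | run made earlier |  |
| dawn | 11 mM | 2 equiv | run made earlier |  |
| dusk | 24 mM | 2 equiv | run made earlier |  |
| maple | 16 mM | 2.00 equiv (fed, over 25 h) | all else is in the flask from the start; the feed brings no volume worth counting | 30 h |
| alder | 16 mM | 2.00 equiv | everything together at the start | 30 h |
| ash | 16 mM | 2.00 equiv (in portions, 3, over 25 h) | first portion at the start, last at 25 h | 30 h |
| oak | 16 mM (fed, over 25 h) | 2.00 equiv | all else is in the flask from the start; the feed brings no volume worth counting | 30 h |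

- midnight (time / h: double product / %, triple product / %): 2.50: 54.5, 7.5; 4.00: 47.7, 9.6; 6.00: 39.2, 11.0; 10.0: 28.2, 10.8; 20.0: 17.9, 11.3; 30.0: 16.8, 12.8
- dawn (time / h: double product / %, triple product / %): 3.00: 51.1, 8.3; 6.00: 41.1, 8.5; 10.0: 30.6, 10.4; 12.0: 26.3, 11.6; 15.0: 22.1, 12.9; 20.0: 18.5, 10.6
- dusk (time / h: double product / %, triple product / %): 1.33: 59.8, 7.9; 2.50: 56.3, 8.6; 4.00: 47.1, 14.3; 6.00: 39.5, 11.2; 10.0: 27.7, 13.3; 20.0: 19.3, 13.0

(standard deviation of a reading: 1 percentage point)



* the flask that comes out highest in share of double product in double product plus triple product, or "all alike" when all lie within 1.5 percentage points (maple / alder / ash / oak / all alike)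
* share of double product in double product plus triple product at the end, maple
* share of double product in double product plus triple product at the end, alder
* share of double product in double product plus triple product at the end, ash
* share of double product in double product plus triple product at the end, oak

**Fast rung.** Start with what is over before the first reading: at 1.33 h dusk already shows 59.8% double product. Next compare concentrations. At 10.0 h, midnight (16 mM) reads 28.2% and dusk (24 mM) reads 27.7%, so read the later fall as first-order.

**Middle rung.** Take midnight's last reading as the plateau. The excess of double product above it falls at 0.159 h⁻¹, a half-life of 4.35 h, shorter than the 30 h of the run. Run that excess back to zero time, and the double pool reads 73.0%. Call the part of this pool still standing as double product when the fall ends the standing share: 23.0%, an equilibrium fraction if the loss is reversible.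

**Slow rung.** After 6.00 h, midnight's double product loses 22 percentage points while triple product gains 1.8 points, less than that loss. Treat triple product as the correction to the standing double product.

**My reckoning.** Alder should match midnight at 56.8%. Oak has its reagent charge in the flask from the start, while its substrate enters over 25 h, so the first double product formed there meets reagent near its charged level. Expect more triple product in oak; as a trial figure of my own, not a computed amount, 25.6% would give a share of 39.6%. Choose between maple and ash, not oak.

**The forecast.** It gives maple 58%, alder 57%, ash 58% and oak 63%, and picks oak: “The share therefore depends mainly on material age.” It agrees with my reckoning on alder and differs on oak.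

**The result.** The highest is ash, at 67.7%. Maple gives 57.7%, alder 57.6% and oak 28.1%.

    reagent + single product → double product + by-product (k = 2.10 M⁻¹ min⁻¹)
    reagent + double product → triple product + by-product (k = 0.170 M⁻¹ min⁻¹)
    substrate + reagent → single product + by-product (k = 2.50 M⁻¹ min⁻¹)
    single product → side product (k = 0.00130 min⁻¹)
    double product ⇌ isomer of the product (K = 3.50, k = 0.00230 min⁻¹)

**Oak's pool.** At 11.7 h in oak, reagent uses double product 1.1 times as fast as the forward turning to isomer of the product does. At 30.0 h, oak holds 32.6% triple product against alder's 12.5%. Double product over double product plus isomer of the product stands at 28.9% in oak at 30.0 h. Read at 3.0 d, the same flask gives 22.2%, beside the standing share of 23.0%.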